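**Retrosynthetic overview**

1. Target 23 is opened at the two aryl silyl ethers and at the four aryl ester C–O bonds, giving tetraol 20 and four units of carboxylate 19.
2. Tetraol 20 goes back through dihydroxyquinone 11 and dimethoxyquinone 10 to tetramethoxyterphenyl 9; only the oxidation state of ring A changes.
3. The strategy rests on ring A, the central benzene ring: it carries oxygen on C2', C3', C5' and C6' and carbon only on the para pair C1'/C4'. These two carbons map onto the two carbonyl carbons of tetramethoxy-1,4-benzoquinone 3, so 9 is cut at both aryl–ring A bonds into 3 and two equivalents of aryllithium 7.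
4. Carboxylate 19 comes from Z-selective olefination of epoxyaldehyde 15, whose two stereocentres are set by Katsuki–Sharpless epoxidation of (E)-but-2-en-1-ol.
5. Ring order: ring A is taken from chloranil and re-aromatised in step 3, the outer rings B and C come from 4-bromophenol, and the oxirane (the only ring actually built, step 6) is attached four times in step 11.

Key step: step 3

Remark: the four acyl groups are read from the SMILES as (2Z)-3-[(2S,3S)-3-methyloxiran-2-yl]prop-2-enoyl (trans-epoxide, (2Z,4S,5S)-4,5-epoxyhex-2-enoyl). The free acid is assumed to lactonise easily by opening its own epoxide, so it is handled only as its potassium salt.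

**Route**

Step 1
Reactants: 1 chloranil; 2 sodium methoxide
Product: 3 2,3,5,6-tetramethoxy-1,4-benzoquinone
Conditions: NaOCH3 (6 equiv), CH3OH, reflux
Reagents that add atoms: sodium methoxide 2, C[O-].[Na+]
Why: Fourfold addition–elimination (vinylogous acyl substitution) of methoxide on the chloroquinone should replace every chloride, the excess of methoxide and heat driving the slower third and fourth exchanges.

Step 2
Reactants: 4 4-bromophenol; 5 chlorotriisopropylsilane
Product: 6 (4-bromophenoxy)triisopropylsilane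
Conditions: iPr3SiCl, imidazole, DMF, rt
Reagents that add atoms: chlorotriisopropylsilane 5, CC(C)[Si](Cl)(C(C)C)C(C)C
Why: Imidazole-promoted O-silylation of a phenol should give the bulky aryl silyl ether, chosen because it resists aryllithium formation, cold aqueous acid and Lewis acid better than smaller silyl groups.

Step 3
Reactants: 3 2,3,5,6-tetramethoxy-1,4-benzoquinone; 6 (4-bromophenoxy)triisopropylsilane (2.4 equiv)
Product: 9 2',3',5',6'-tetramethoxy-4,4''-bis(triisopropylsilyloxy)-1,1':4',1''-terphenyl, via aryllithium 7 (not isolated), via dienediol 8 (not isolated)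
Conditions: 6, n-C4H9Li (2.3 equiv), THF, −78 °C; then 3, THF, −78 → 0 °C; then SnCl2·2H2O (4 equiv), conc. HCl, THF, 0 °C → rt
Reagents that add atoms: (4-bromophenoxy)triisopropylsilane 6 as aryllithium 7, [Li]c1ccc(O[Si](C(C)C)(C(C)C)C(C)C)cc1
Why: Bromine–lithium exchange gives 7, which should add 1,2 to one carbonyl of 3 and then to the remaining cross-conjugated carbonyl of the lithium quinolate, so that both aryl–ring A bonds form at the carbons that become C1' and C4'. Acid then ionises each tertiary carbinol of 8, which is doubly allylic and benzylic and is further stabilised by the methoxy groups at the termini of the pentadienyl cation and by the para-silyloxy aryl group, and divalent tin supplies the two electrons that complete loss of both hydroxyls and aromatise ring A. The closest known reaction type is the double addition of aryllithium reagents to 1,4-quinones followed by SnCl2/HCl reductive aromatisation of the 1,4-diarylcyclohexa-2,5-diene-1,4-diols, as used for oligoarenes and acenes. No ring is closed and no stereocentre remains, since the cis and trans diols converge on the same arene. The step needs 1,2-addition to win over conjugate addition with loss of methoxide and over electron transfer; the hard aryllithium at −78 °C and the electron-rich, weakly oxidising tetramethoxyquinone favour this, and because only the carbonyl carbons lose oxygen the para relationship of the aryl groups is fixed by 3. The aryl triisopropylsilyl ethers should tolerate n-C4H9Li at −78 °C and brief contact with cold aqueous HCl.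

Step 4
Reactants: 9 2',3',5',6'-tetramethoxy-4,4''-bis(triisopropylsilyloxy)-1,1':4',1''-terphenyl
Product: 10 2,5-dimethoxy-3,6-bis[4-(triisopropylsilyloxy)phenyl]-1,4-benzoquinone
Conditions: (NH4)2Ce(NO3)6 (2.5 equiv), CH3CN/CH2Cl2/H2O, 0 °C
Reagents that add atoms: water, O
Why: Oxidative demethylation by tetravalent cerium should oxidise the most electron-rich ring (the tetramethoxy ring A) to its radical cation, water attacks a para pair of methoxy-bearing carbons with loss of methanol, and both para pairs are equivalent by symmetry, so one para-quinone results.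

Step 5
Reactants: 10 2,5-dimethoxy-3,6-bis[4-(triisopropylsilyloxy)phenyl]-1,4-benzoquinone
Product: 11 2,5-dihydroxy-3,6-bis[4-(triisopropylsilyloxy)phenyl]-1,4-benzoquinone
Conditions: BCl3 (3 equiv), CH2Cl2, −78 → 0 °C; then H2O
Reagents that add atoms: none
Why: Chelation-assisted Lewis acid ether cleavage should remove exactly the two methyl groups that sit next to a quinone carbonyl (boron bridges C=O and OCH3, chloride attacks the methyl group), a non-basic alternative to hydroxide hydrolysis, which would endanger the base-labile aryl silyl ethers.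

Step 6
Reactants: 12 (E)-but-2-en-1-ol; 13 tert-butyl hydroperoxide
Product: 14 [(2S,3S)-3-methyloxiran-2-yl]methanol
Conditions: Ti(OiPr)4 (5 mol %), L-(+)-diisopropyl tartrate (6 mol %), t-BuOOH, 4 Å molecular sieves, CH2Cl2, −20 °C; non-aqueous work-up, distillation
Reagents that add atoms: tert-butyl hydroperoxide 13, CC(C)(C)OO
Why: Katsuki–Sharpless asymmetric epoxidation, in which the L-(+)-tartrate ligand on titanium directs oxygen to the alkene face that gives the (2S,3S)-epoxy alcohol, and the stereospecific syn oxygen transfer to the E-alkene fixes the trans relationship.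

Step 7
Reactants: 14 [(2S,3S)-3-methyloxiran-2-yl]methanol
Product: 15 (2R,3S)-3-methyloxirane-2-carbaldehyde
Conditions: PhI(OAc)2, TEMPO (10 mol %), CH2Cl2, 0 °C → rt; cold NaHCO3 wash, used as dried CH2Cl2 solution
Reagents that add atoms: none
Why: Oxoammonium-mediated oxidation of the primary alcohol under non-basic conditions should stop at the aldehyde without touching the epoxide or either stereocentre (the descriptor at C2 changes from S to R only because the formyl group outranks the ring carbon).

Step 8
Reactants: 15 (2R,3S)-3-methyloxirane-2-carbaldehyde; 16 methyl bis(2,2,2-trifluoroethyl)phosphonoacetate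
Product: 17 methyl (2Z)-3-[(2S,3S)-3-methyloxiran-2-yl]prop-2-enoate
Conditions: 16, KN(SiMe3)2, 18-crown-6, THF, −78 °C; then 15
Reagents that add atoms: methyl bis(2,2,2-trifluoroethyl)phosphonoacetate 16, COC(=O)CP(=O)(OCC(F)(F)F)OCC(F)(F)F
Why: Still–Gennari modification of the Horner–Wadsworth–Emmons reaction, in which the electron-poor trifluoroethyl phosphonate with a dissociated potassium counter-ion makes elimination from the kinetic adduct fast and irreversible and so should give the Z-enoate, while the epoxide stereocentres stay unchanged at −78 °C.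

Step 9
Reactants: 17 methyl (2Z)-3-[(2S,3S)-3-methyloxiran-2-yl]prop-2-enoate; 18 potassium trimethylsilanolate
Product: 19 potassium (2Z)-3-[(2S,3S)-3-methyloxiran-2-yl]prop-2-enoate
Conditions: KOSiMe3 (1.05 equiv), Et2O/THF, 0 °C → rt; salt filtered under Ar and dried
Reagents that add atoms: potassium trimethylsilanolate 18, C[Si](C)(C)[O-].[K+]
Why: Anhydrous silanolate cleavage of a methyl ester should deliver the carboxylate as a salt that precipitates, so the free acid, which would open its own epoxide to a lactone, is never formed and the Z-alkene is not exposed to aqueous base.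

Step 10
Reactants: 11 2,5-dihydroxy-3,6-bis[4-(triisopropylsilyloxy)phenyl]-1,4-benzoquinone
Product: 20 4,4''-bis(triisopropylsilyloxy)-1,1':4',1''-terphenyl-2',3',5',6'-tetrol
Conditions: Na2S2O4, EtOAc/H2O, rt, Ar; used at once
Reagents that add atoms: none
Why: Dithionite reduction of a quinone to its hydroquinone under near-neutral aqueous conditions should give the air-sensitive tetraol without affecting the aryl silyl ethers.

Step 11
Reactants: 20 4,4''-bis(triisopropylsilyloxy)-1,1':4',1''-terphenyl-2',3',5',6'-tetrol; 19 potassium (2Z)-3-[(2S,3S)-3-methyloxiran-2-yl]prop-2-enoate (6 equiv)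
Product: 22 4,4''-bis(triisopropylsilyloxy)-1,1':4',1''-terphenyl-2',3',5',6'-tetrayl tetrakis{(2Z)-3-[(2S,3S)-3-methyloxiran-2-yl]prop-2-enoate}, via mixed anhydride 21 (not isolated)
Conditions: 19, 2,4,6-Cl3C6H2COCl (6 equiv), 18-crown-6 (cat.), THF, 0 °C; then 20, iPr2NEt, DMAP (0.4 equiv), THF/toluene, 0 °C → rt, Ar
Reagents that add atoms: potassium (2Z)-3-[(2S,3S)-3-methyloxiran-2-yl]prop-2-enoate 19, C[C@@H]1O[C@H]1/C=C\C(=O)[O-].[K+]
Why: Yamaguchi esterification, in which the carboxylate salt and the hindered aroyl chloride give mixed anhydride 21 without passing through the free acid, and DMAP should transfer the less hindered enoyl group to each of the four ring A hydroxyls at low temperature, leaving the Z-alkene and the epoxide stereocentres as they are.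

Step 12
Reactants: 22 4,4''-bis(triisopropylsilyloxy)-1,1':4',1''-terphenyl-2',3',5',6'-tetrayl tetrakis{(2Z)-3-[(2S,3S)-3-methyloxiran-2-yl]prop-2-enoate}
Product: 23 4,4''-dihydroxy-1,1':4',1''-terphenyl-2',3',5',6'-tetrayl tetrakis{(2Z)-3-[(2S,3S)-3-methyloxiran-2-yl]prop-2-enoate} (CNP0249571.1)
Conditions: Bu4NF (2.5 equiv), AcOH (3 equiv), THF, 0 °C
Reagents that add atoms: none
Why: Fluoride-induced cleavage of the aryl Si–O bonds is fast because phenoxide is a good leaving group on silicon, and the acetic acid buffer should protonate the liberated phenoxides at once so that the four activated aryl esters and the vinyl epoxides are not exposed to base.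

**Compound list**

1 | chloranil (2,3,5,6-tetrachloro-1,4-benzoquinone) | O=C1C(Cl)=C(Cl)C(=O)C(Cl)=C1Cl | starting material
2 | sodium methoxide | C[O-].[Na+] | starting material
3 | 2,3,5,6-tetramethoxy-1,4-benzoquinone | COC1=C(OC)C(=O)C(OC)=C(OC)C1=O | intermediate
4 | 4-bromophenol | Oc1ccc(Br)cc1 | starting material
5 | chlorotriisopropylsilane | CC(C)[Si](Cl)(C(C)C)C(C)C | starting material
6 | (4-bromophenoxy)triisopropylsilane | CC(C)[Si](Oc1ccc(Br)cc1)(C(C)C)C(C)C | intermediate
7 | 4-(triisopropylsilyloxy)phenyllithium | [Li]c1ccc(O[Si](C(C)C)(C(C)C)C(C)C)cc1 | intermediate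
8 | 2,3,5,6-tetramethoxy-1,4-bis[4-(triisopropylsilyloxy)phenyl]cyclohexa-2,5-diene-1,4-diol (cis/trans mixture, formed as its dilithium salt) | COC1=C(OC)C(O)(c2ccc(O[Si](C(C)C)(C(C)C)C(C)C)cc2)C(OC)=C(OC)C1(O)c1ccc(O[Si](C(C)C)(C(C)C)C(C)C)cc1 | intermediate
9 | 2',3',5',6'-tetramethoxy-4,4''-bis(triisopropylsilyloxy)-1,1':4',1''-terphenyl | COc1c(OC)c(-c2ccc(O[Si](C(C)C)(C(C)C)C(C)C)cc2)c(OC)c(OC)c1-c1ccc(O[Si](C(C)C)(C(C)C)C(C)C)cc1 | intermediate
10 | 2,5-dimethoxy-3,6-bis[4-(triisopropylsilyloxy)phenyl]-1,4-benzoquinone | COC1=C(c2ccc(O[Si](C(C)C)(C(C)C)C(C)C)cc2)C(=O)C(OC)=C(c2ccc(O[Si](C(C)C)(C(C)C)C(C)C)cc2)C1=O | intermediate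
11 | 2,5-dihydroxy-3,6-bis[4-(triisopropylsilyloxy)phenyl]-1,4-benzoquinone | OC1=C(c2ccc(O[Si](C(C)C)(C(C)C)C(C)C)cc2)C(=O)C(O)=C(c2ccc(O[Si](C(C)C)(C(C)C)C(C)C)cc2)C1=O | intermediate
12 | (E)-but-2-en-1-ol | C/C=C/CO | starting material
13 | tert-butyl hydroperoxide | CC(C)(C)OO | starting material
14 | [(2S,3S)-3-methyloxiran-2-yl]methanol | C[C@@H]1O[C@H]1CO | intermediate
15 | (2R,3S)-3-methyloxirane-2-carbaldehyde | C[C@@H]1O[C@H]1C=O | intermediate
16 | methyl bis(2,2,2-trifluoroethyl)phosphonoacetate | COC(=O)CP(=O)(OCC(F)(F)F)OCC(F)(F)F | starting material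
17 | methyl (2Z)-3-[(2S,3S)-3-methyloxiran-2-yl]prop-2-enoate | C[C@@H]1O[C@H]1/C=C\C(=O)OC | intermediate
18 | potassium trimethylsilanolate | C[Si](C)(C)[O-].[K+] | starting material
19 | potassium (2Z)-3-[(2S,3S)-3-methyloxiran-2-yl]prop-2-enoate | C[C@@H]1O[C@H]1/C=C\C(=O)[O-].[K+] | intermediate
20 | 4,4''-bis(triisopropylsilyloxy)-1,1':4',1''-terphenyl-2',3',5',6'-tetrol | Oc1c(O)c(-c2ccc(O[Si](C(C)C)(C(C)C)C(C)C)cc2)c(O)c(O)c1-c1ccc(O[Si](C(C)C)(C(C)C)C(C)C)cc1 | intermediate
21 | (2Z)-3-[(2S,3S)-3-methyloxiran-2-yl]prop-2-enoic 2,4,6-trichlorobenzoic anhydride | C[C@@H]1O[C@H]1/C=C\C(=O)OC(=O)c1c(Cl)cc(Cl)cc1Cl | intermediate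
22 | 4,4''-bis(triisopropylsilyloxy)-1,1':4',1''-terphenyl-2',3',5',6'-tetrayl tetrakis{(2Z)-3-[(2S,3S)-3-methyloxiran-2-yl]prop-2-enoate} | C[C@@H]1O[C@H]1/C=C\C(=O)Oc1c(OC(=O)/C=C\[C@@H]2O[C@H]2C)c(-c2ccc(O[Si](C(C)C)(C(C)C)C(C)C)cc2)c(OC(=O)/C=C\[C@@H]2O[C@H]2C)c(OC(=O)/C=C\[C@@H]2O[C@H]2C)c1-c1ccc(O[Si](C(C)C)(C(C)C)C(C)C)cc1 | intermediate
23 | 4,4''-dihydroxy-1,1':4',1''-terphenyl-2',3',5',6'-tetrayl tetrakis{(2Z)-3-[(2S,3S)-3-methyloxiran-2-yl]prop-2-enoate} (CNP0249571.1) | C[C@@H]1O[C@H]1/C=C\C(=O)Oc1c(OC(=O)/C=C\[C@@H]2O[C@H]2C)c(-c2ccc(O)cc2)c(OC(=O)/C=C\[C@@H]2O[C@H]2C)c(OC(=O)/C=C\[C@@H]2O[C@H]2C)c1-c1ccc(O)cc1 | target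

**Summary**

Total step count: 12.
Longest linear sequence: 7 steps (1, 3, 4, 5, 10, 11, 12 from chloranil; equally 2, 3, 4, 5, 10, 11, 12 from 4-bromophenol). The acyl fragment takes 4 steps (6 to 9) and joins in step 11.

**Steps most likely to fail, with fallbacks**

Step 3. The aryllithium may add in conjugate fashion with loss of methoxide, or transfer an electron to the quinone. The enol ethers of the diol may also hydrolyse in acid before the tin reduction aromatises the ring. The fallback sets out from 1 and 6 and builds the two aryl–ring A bonds by cross-coupling instead. Chloranil 1 with two equivalents of NaOCH3 in CH3OH at 0 °C should give 2,5-dichloro-3,6-dimethoxy-1,4-benzoquinone F1. Bromide 6 is lithiated with n-C4H9Li, trapped with B(OiPr)3 and hydrolysed with dilute HCl to [4-(triisopropylsilyloxy)phenyl]boronic acid F2. Double Suzuki–Miyaura coupling of F1 with F2 (Pd(OAc)2, 2-dicyclohexylphosphino-2',6'-dimethoxybiphenyl, anhydrous K3PO4, toluene, 80 °C) should give quinone 10. The route is rejoined at 10, and steps 3 and 4 are bypassed.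

Step 11. Acylation may stop before all four hindered hydroxyls have reacted. The Z-enoyl group may isomerise to E through reversible conjugate addition of DMAP to the acylpyridinium ion. The tetraol may be re-oxidised under the basic conditions, and the acyl donor may lactonise. The fallback sets out from 15 and 20 and brings in the cis-alkene only after esterification. Aldehyde 15 with dimethyl (1-diazo-2-oxopropyl)phosphonate and K2CO3 in CH3OH (Ohira–Bestmann homologation) should give (2S,3S)-2-ethynyl-3-methyloxirane F3. Deprotonation with n-C4H9Li in THF at −78 °C, carboxylation with CO2 and cold NaHSO4 work-up should give (4S,5S)-4,5-epoxyhex-2-ynoic acid F4, whose linear alkyne cannot reach its own epoxide. Steglich esterification of 20 with F4 (dicyclohexylcarbodiimide, catalytic DMAP, CH2Cl2, 0 °C) should give 4,4''-bis(triisopropylsilyloxy)-1,1':4',1''-terphenyl-2',3',5',6'-tetrayl tetrakis{3-[(2S,3S)-3-methyloxiran-2-yl]prop-2-ynoate} F5. Fourfold syn semi-hydrogenation (H2, Pd/CaCO3 poisoned with Pb(OAc)2, quinoline, EtOAc) should then give 22, where the route is rejoined.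

Step 12. Fluoride or the liberated phenoxide may cleave or transfer the activated aryl esters, and the vinyl epoxides may be opened during the longer exposure that the robust triisopropylsilyl ethers need. The fallback sets out from 11 and exchanges the silyl group for one that leaves under non-basic conditions. Bu4NF in THF should convert 11 into 2,5-dihydroxy-3,6-bis(4-hydroxyphenyl)-1,4-benzoquinone (atromentin) F6. tert-Butylchlorodimethylsilane and imidazole in DMF, followed by an aqueous work-up that hydrolyses the labile silyl esters of the vinylogous acid hydroxyls, should give 2,5-dihydroxy-3,6-bis[4-(tert-butyldimethylsilyloxy)phenyl]-1,4-benzoquinone F7. Na2S2O4 reduction as in step 10 should give 4,4''-bis(tert-butyldimethylsilyloxy)-1,1':4',1''-terphenyl-2',3',5',6'-tetrol F8. Acylation with 19 through 21 as in step 11 should give 4,4''-bis(tert-butyldimethylsilyloxy)-1,1':4',1''-terphenyl-2',3',5',6'-tetrayl tetrakis{(2Z)-3-[(2S,3S)-3-methyloxiran-2-yl]prop-2-enoate} F9. The more labile aryl silyl ethers of F9 are then cleaved with HF·pyridine buffered with excess pyridine in THF at 0 °C, which should give target 23 directly.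

**Further compounds**

F1 | step 3 | 2,5-dichloro-3,6-dimethoxy-1,4-benzoquinone | COC1=C(Cl)C(=O)C(OC)=C(Cl)C1=O
F2 | step 3 | [4-(triisopropylsilyloxy)phenyl]boronic acid | OB(O)c1ccc(O[Si](C(C)C)(C(C)C)C(C)C)cc1
F3 | step 11 | (2S,3S)-2-ethynyl-3-methyloxirane | C[C@@H]1O[C@H]1C#C
F4 | step 11 | (4S,5S)-4,5-epoxyhex-2-ynoic acid | C[C@@H]1O[C@H]1C#CC(=O)O
F5 | step 11 | 4,4''-bis(triisopropylsilyloxy)-1,1':4',1''-terphenyl-2',3',5',6'-tetrayl tetrakis{3-[(2S,3S)-3-methyloxiran-2-yl]prop-2-ynoate} | C[C@@H]1O[C@H]1C#CC(=O)Oc1c(OC(=O)C#C[C@@H]2O[C@H]2C)c(-c2ccc(O[Si](C(C)C)(C(C)C)C(C)C)cc2)c(OC(=O)C#C[C@@H]2O[C@H]2C)c(OC(=O)C#C[C@@H]2O[C@H]2C)c1-c1ccc(O[Si](C(C)C)(C(C)C)C(C)C)cc1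
F6 | step 12 | 2,5-dihydroxy-3,6-bis(4-hydroxyphenyl)-1,4-benzoquinone (atromentin) | OC1=C(c2ccc(O)cc2)C(=O)C(O)=C(c2ccc(O)cc2)C1=O
F7 | step 12 | 2,5-dihydroxy-3,6-bis[4-(tert-butyldimethylsilyloxy)phenyl]-1,4-benzoquinone | OC1=C(c2ccc(O[Si](C)(C)C(C)(C)C)cc2)C(=O)C(O)=C(c2ccc(O[Si](C)(C)C(C)(C)C)cc2)C1=O
F8 | step 12 | 4,4''-bis(tert-butyldimethylsilyloxy)-1,1':4',1''-terphenyl-2',3',5',6'-tetrol | Oc1c(O)c(-c2ccc(O[Si](C)(C)C(C)(C)C)cc2)c(O)c(O)c1-c1ccc(O[Si](C)(C)C(C)(C)C)cc1
F9 | step 12 | 4,4''-bis(tert-butyldimethylsilyloxy)-1,1':4',1''-terphenyl-2',3',5',6'-tetrayl tetrakis{(2Z)-3-[(2S,3S)-3-methyloxiran-2-yl]prop-2-enoate} | C[C@@H]1O[C@H]1/C=C\C(=O)Oc1c(OC(=O)/C=C\[C@@H]2O[C@H]2C)c(-c2ccc(O[Si](C)(C)C(C)(C)C)cc2)c(OC(=O)/C=C\[C@@H]2O[C@H]2C)c(OC(=O)/C=C\[C@@H]2O[C@H]2C)c1-c1ccc(O[Si](C)(C)C(C)(C)C)cc1
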